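## Retrosynthetic overview

1. Target 22 ⇐ 21: the C9 ketone is unmasked last by chemoselective ozonolysis of a C9 methylidene group.
2. 21 ⇐ 18 + 20: a new chromium-catalysed, acyl-transfer-terminated Barbier macrocyclisation forms C7–C8, closes the ten-membered ring A, unveils the α-methylene lactone, installs the C8 ester and sets C7 and C8.
3. 18 ⇐ 15 + 16: the butenolide ring B is made first, by esterification and ring-closing metathesis; ring A follows.
4. 15 ⇐ 7 + 8: C5/C6 come from a Brown (Z)-γ-alkoxyallylboration; C4 comes from Sharpless epoxidation followed by hydride opening.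
5. 7 ⇐ 1: (R)-citronellal supplies C8–C10, C1–C5, both methyl groups and the C10 stereocentre; α-methylenation masks C9.

Atom labels (germacranolide numbering): C4 = C(OH)CH3, C5 = CH–O-isobutyrate, C6 = lactone CH–O, C7 = ring-fusion CH, C8 = CH–O-methylbutanoate, C9 = C=O, C10 = CH(CH3), C11/C12/C13 = lactone α-carbon/carbonyl/exocyclic CH2.

Assumption: only substrates, carbon building blocks whose atoms reach the target, and their intermediates are numbered; auxiliary reagents are given by name and SMILES where they add atoms.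

## Route

Step 1
Reactants: 1 (3R)-3,7-dimethyloct-6-enal [(R)-citronellal]
Product: 2 (3R)-3,7-dimethyl-2-methylideneoct-6-enal
Conditions: 37% aq. HCHO, pyrrolidine (10 mol %), EtCO2H (10 mol %), i-PrOH, 45 °C
Reagents that add atoms: formaldehyde, C=O
Why: Organocatalytic Mannich condensation/elimination (aldehyde α-methylenation) installs the methylidene that masks the C9 ketone; the C10 stereocentre is β to the carbonyl, is not enolisable and is untouched.

Step 2
Reactants: 2 (3R)-3,7-dimethyl-2-methylideneoct-6-enal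
Product: 3 (3R)-3,7-dimethyl-2-methylideneoct-6-en-1-ol
Conditions: NaBH4, CeCl3·7H2O, MeOH, 0 °C
Reagents that add atoms: none
Why: Luche reduction gives clean 1,2-reduction of the 2-substituted acrolein.

Step 3
Reactants: 3 (3R)-3,7-dimethyl-2-methylideneoct-6-en-1-ol
Product: 4 (3R)-2-[(methoxymethoxy)methyl]-3,7-dimethylocta-1,6-diene
Conditions: MOMCl, i-Pr2NEt, CH2Cl2, 0 °C to rt
Reagents that add atoms: chloromethyl methyl ether, COCCl
Why: Standard MOM ether formation masks the C8 allylic alcohol, so that only one free allylic alcohol is present in the later Sharpless epoxidation and hydride steps.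

Step 4
Reactants: 4 (3R)-2-[(methoxymethoxy)methyl]-3,7-dimethylocta-1,6-diene
Product: 5 (2E,6R)-7-[(methoxymethoxy)methyl]-2,6-dimethylocta-2,7-dien-1-ol
Conditions: SeO2 (0.5 equiv), t-BuOOH (3 equiv), salicylic acid (10 mol %), CH2Cl2, 0 °C to rt
Reagents that add atoms: selenium dioxide, O=[Se]=O (delivers the oxygen); tert-butyl hydroperoxide, CC(C)(C)OO (reoxidant and ultimate oxygen source)
Why: SeO2 allylic oxidation (ene reaction then [2,3]-sigmatropic shift) hydroxylates the (E)-methyl group of the more electron-rich trisubstituted alkene, giving the (E)-allylic alcohol (C5).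

Step 5
Reactants: 5 (2E,6R)-7-[(methoxymethoxy)methyl]-2,6-dimethylocta-2,7-dien-1-ol
Product: 6 [(2R,3R)-3-{(3R)-4-[(methoxymethoxy)methyl]-3-methylpent-4-en-1-yl}-2-methyloxiran-2-yl]methanol
Conditions: Ti(OiPr)4 (10 mol %), D-(−)-diethyl tartrate (12 mol %), t-BuOOH, 4 Å MS, CH2Cl2, −20 °C
Reagents that add atoms: tert-butyl hydroperoxide, CC(C)(C)OO
Why: Sharpless asymmetric epoxidation; the D-(−)-tartrate catalyst delivers oxygen to the face of the (E)-2-methyl allylic alcohol that gives the (2R,3R)-epoxide, which fixes the C4 configuration.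

Step 6
Reactants: 6 [(2R,3R)-3-{(3R)-4-[(methoxymethoxy)methyl]-3-methylpent-4-en-1-yl}-2-methyloxiran-2-yl]methanol
Product: 7 (2S,3R)-3-{(3R)-4-[(methoxymethoxy)methyl]-3-methylpent-4-en-1-yl}-2-methyloxirane-2-carbaldehyde
Conditions: Dess–Martin periodinane, pyridine, CH2Cl2, 0 °C to rt
Reagents that add atoms: none
Why: Buffered Dess–Martin oxidation gives the α-quaternary (non-epimerisable) epoxy aldehyde without opening the epoxide.

Step 7
Reactants: 7 (2S,3R)-3-{(3R)-4-[(methoxymethoxy)methyl]-3-methylpent-4-en-1-yl}-2-methyloxirane-2-carbaldehyde, 8 3-(methoxymethoxy)prop-1-ene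
Product: 10 (1R,2S)-2-(methoxymethoxy)-1-[(2R,3R)-3-{(3R)-4-[(methoxymethoxy)methyl]-3-methylpent-4-en-1-yl}-2-methyloxiran-2-yl]but-3-en-1-ol, via alkoxyallylborane 9 (not isolated)
Conditions: 8, s-BuLi, THF, −78 °C; (+)-Ipc2BOMe; BF3·OEt2; then 7, −78 °C to rt; HOCH2CH2NH2 work-up
Reagents that add atoms: 3-(methoxymethoxy)prop-1-ene (8), C=CCOCOC
Why: Brown γ-alkoxyallylboration: the (Z)-alkoxyallylborane reacts through a chair Zimmerman–Traxler transition state, so C5–OH and C6–OMOM come out syn, and the Ipc ligands derived from (−)-α-pinene select the aldehyde face that gives the 5R,6S configuration (reagent control, reinforced by the Felkin preference of the epoxy aldehyde).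

Step 8
Reactants: 10 (1R,2S)-2-(methoxymethoxy)-1-[(2R,3R)-3-{(3R)-4-[(methoxymethoxy)methyl]-3-methylpent-4-en-1-yl}-2-methyloxiran-2-yl]but-3-en-1-ol
Product: 11 (3S,4R,5S,9R)-3-(methoxymethoxy)-10-[(methoxymethoxy)methyl]-5,9-dimethylundeca-1,10-diene-4,5-diol
Conditions: LiAlH4, THF, 0 °C to rt; aq. KNaC4H4O6 (potassium sodium tartrate) work-up
Reagents that add atoms: none
Why: Hydride opens the trisubstituted epoxide by SN2 attack at the less substituted carbon C3, so the C4–O bond is retained and the (4S) tertiary alcohol of the target is revealed.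

Step 9
Reactants: 11 (3S,4R,5S,9R)-3-(methoxymethoxy)-10-[(methoxymethoxy)methyl]-5,9-dimethylundeca-1,10-diene-4,5-diol, 12 2-methylpropanoyl chloride
Product: 13 (3S,4R,5S,9R)-5-hydroxy-3-(methoxymethoxy)-10-[(methoxymethoxy)methyl]-5,9-dimethylundeca-1,10-dien-4-yl 2-methylpropanoate
Conditions: 12, pyridine, DMAP (5 mol %), CH2Cl2, 0 °C
Reagents that add atoms: 2-methylpropanoyl chloride (12), CC(C)C(Cl)=O
Why: DMAP-catalysed acylation occurs only at the secondary C5 hydroxyl (the tertiary C4 hydroxyl is inert), installing the isobutyrate of the target.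

Step 10
Reactants: 13 (3S,4R,5S,9R)-5-hydroxy-3-(methoxymethoxy)-10-[(methoxymethoxy)methyl]-5,9-dimethylundeca-1,10-dien-4-yl 2-methylpropanoate
Product: 14 (3S,4R,5S,9R)-3,5-dihydroxy-10-(hydroxymethyl)-5,9-dimethylundeca-1,10-dien-4-yl 2-methylpropanoate
Conditions: ZnBr2, n-PrSH, CH2Cl2, 0 °C to rt, 15 min
Reagents that add atoms: none
Why: Lewis-acid-activated thiolysis of both MOM acetals is fast and non-hydrolytic, freeing the C6 and C8 hydroxyls without ester cleavage or acyl migration.

Step 11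
Reactants: 14 (3S,4R,5S,9R)-3,5-dihydroxy-10-(hydroxymethyl)-5,9-dimethylundeca-1,10-dien-4-yl 2-methylpropanoate
Product: 15 (3S,4R,5S,9R)-10-formyl-3,5-dihydroxy-5,9-dimethylundeca-1,10-dien-4-yl 2-methylpropanoate
Conditions: TEMPO (10 mol %), PhI(OAc)2, CH2Cl2, 0 °C to rt
Reagents that add atoms: none
Why: The oxoammonium (TEMPO) oxidation is selective for the primary allylic alcohol over the secondary and tertiary hydroxyls, giving the 2-substituted acrolein (C8 aldehyde).

Step 12
Reactants: 15 (3S,4R,5S,9R)-10-formyl-3,5-dihydroxy-5,9-dimethylundeca-1,10-dien-4-yl 2-methylpropanoate, 16 2-(bromomethyl)prop-2-enoic acid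
Product: 17 (3S,4R,5S,9R)-10-formyl-5-hydroxy-5,9-dimethyl-4-[(2-methylpropanoyl)oxy]undeca-1,10-dien-3-yl 2-(bromomethyl)prop-2-enoate
Conditions: 16, DIC, DMAP (10 mol %), CH2Cl2, −10 to 0 °C
Reagents that add atoms: 2-(bromomethyl)prop-2-enoic acid (16), C=C(CBr)C(=O)O
Why: Steglich esterification acylates the only reactive (secondary allylic C6) hydroxyl and brings in C11–C13 with the allylic bromide already in place; low temperature and catalytic DMAP limit attack on the bromide.

Step 13
Reactants: 17 (3S,4R,5S,9R)-10-formyl-5-hydroxy-5,9-dimethyl-4-[(2-methylpropanoyl)oxy]undeca-1,10-dien-3-yl 2-(bromomethyl)prop-2-enoate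
Product: 18 (1R,2S,6R)-1-[(2S)-4-(bromomethyl)-5-oxo-2,5-dihydrofuran-2-yl]-7-formyl-2-hydroxy-2,6-dimethyloct-7-en-1-yl 2-methylpropanoate
Conditions: second-generation Grubbs catalyst (5 mol %), 1,4-benzoquinone (10 mol %), CH2Cl2 (5 mM), 40 °C
Reagents that add atoms: none
Why: Ring-closing metathesis between the vinyl group and the acrylate closes the butenolide (ring B) with loss of ethene and without touching C6; the electron-poor 2-substituted acrolein is a spectator olefin.

Step 14
Reactants: 19 (2R)-2-methylbutanoic acid (two molecules per molecule of 20)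
Product: 20 (2R)-2-methylbutanoic anhydride
Conditions: DCC (0.5 equiv relative to 19), CH2Cl2, 0 °C to rt; filtration
Reagents that add atoms: (2R)-2-methylbutanoic acid (19, the second molecule), CC[C@@H](C)C(=O)O
Why: Carbodiimide dehydration joins two molecules of acid 19 into the symmetric anhydride (DCC takes up the water as the urea) under base-free conditions that do not racemise the α-stereocentre.

Step 15
Reactants: 18 (1R,2S,6R)-1-[(2S)-4-(bromomethyl)-5-oxo-2,5-dihydrofuran-2-yl]-7-formyl-2-hydroxy-2,6-dimethyloct-7-en-1-yl 2-methylpropanoate, 20 (2R)-2-methylbutanoic anhydride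
Product: 21 (3aR,4R,6R,10S,11R,11aS)-10-hydroxy-6,10-dimethyl-3,5-dimethylidene-11-[(2-methylpropanoyl)oxy]-2-oxododecahydrocyclodeca[b]furan-4-yl (2R)-2-methylbutanoate
Conditions: CrCl2 (20 mol %), Mn powder (3 equiv), 20 (2 equiv), THF, 25 °C, syringe-pump addition of 18 over 12 h (final 2 mM)
Reagents that add atoms: (2R)-2-methylbutanoic anhydride (20), CC[C@@H](C)C(=O)OC(=O)[C@H](C)CC
Why: Proposed new method: a chromium-catalysed Barbier macrocyclisation terminated by acyl transfer — divalent chromium (CrCl2, regenerated by Mn) reduces the allylic C–Br bond to an allylchromium species (trivalent chromium) that adds at C7 to the tethered aldehyde through a chair Zimmerman–Traxler transition state, anti to the C5 side chain on the butenolide (trans-fused lactone) and with the enal residue equatorial (anti C7/C8 relation), which gives the C7 and C8 configurations of the target while the double bond moves to the exocyclic C11=C13 position; the trivalent chromium alkoxide is then O-acylated by anhydride 20 instead of the usual chlorosilane, which releases chromium for turnover, installs the C8 ester directly and avoids the chlorosilane-triggered reductive pinacol chemistry of 2-substituted acroleins; the closest known reactions are the stoichiometric CrCl2 Nozaki–Hiyama–Kishi/Barbier allylation of aldehydes with 3-(bromomethyl)furan-2(5H)-ones and chromium-catalytic Nozaki–Hiyama–Kishi couplings turned over with Mn and Me3SiCl, neither of which has been shown as a ten-membered ring closure with this donor or with acyl-transfer turnover.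

Step 16
Reactants: 21 (3aR,4R,6R,10S,11R,11aS)-10-hydroxy-6,10-dimethyl-3,5-dimethylidene-11-[(2-methylpropanoyl)oxy]-2-oxododecahydrocyclodeca[b]furan-4-yl (2R)-2-methylbutanoate
Product: 22 (3aS,4R,6R,10S,11R,11aS)-10-hydroxy-6,10-dimethyl-3-methylidene-11-[(2-methylpropanoyl)oxy]-2,5-dioxododecahydrocyclodeca[b]furan-4-yl (2R)-2-methylbutanoate (CNP0071420.1)
Conditions: O3, pyridine (3 equiv), CH2Cl2, −78 °C, Sudan Red 7B end point
Reagents that add atoms: ozone, [O-][O+]=O
Why: Ozonolysis cleaves the isolated 1,1-disubstituted C9 methylidene faster than the electron-poor conjugated α-methylene lactone (pyridine converts the carbonyl oxide directly to the carbonyl), unveiling the C9 ketone under cold, near-neutral conditions that do not epimerise C8 or C10.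

## Compound list

1 | (3R)-3,7-dimethyloct-6-enal, (R)-citronellal | O=CC[C@H](C)CCC=C(C)C | starting material
2 | (3R)-3,7-dimethyl-2-methylideneoct-6-enal | O=CC(=C)[C@H](C)CCC=C(C)C | intermediate
3 | (3R)-3,7-dimethyl-2-methylideneoct-6-en-1-ol | OCC(=C)[C@H](C)CCC=C(C)C | intermediate
4 | (3R)-2-[(methoxymethoxy)methyl]-3,7-dimethylocta-1,6-diene | COCOCC(=C)[C@H](C)CCC=C(C)C | intermediate
5 | (2E,6R)-7-[(methoxymethoxy)methyl]-2,6-dimethylocta-2,7-dien-1-ol | COCOCC(=C)[C@H](C)CC/C=C(\C)CO | intermediate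
6 | [(2R,3R)-3-{(3R)-4-[(methoxymethoxy)methyl]-3-methylpent-4-en-1-yl}-2-methyloxiran-2-yl]methanol | COCOCC(=C)[C@H](C)CC[C@H]1O[C@]1(C)CO | intermediate
7 | (2S,3R)-3-{(3R)-4-[(methoxymethoxy)methyl]-3-methylpent-4-en-1-yl}-2-methyloxirane-2-carbaldehyde | COCOCC(=C)[C@H](C)CC[C@H]1O[C@]1(C)C=O | intermediate
8 | 3-(methoxymethoxy)prop-1-ene (allyl methoxymethyl ether) | C=CCOCOC | starting material
9 | [(2Z)-3-(methoxymethoxy)prop-2-en-1-yl]bis(isopinocampheyl)borane, Ipc groups from (−)-α-pinene | COCO/C=C\CB([C@H]1C[C@H]2C[C@@H]([C@@H]1C)C2(C)C)[C@H]1C[C@H]2C[C@@H]([C@@H]1C)C2(C)C | intermediate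
10 | (1R,2S)-2-(methoxymethoxy)-1-[(2R,3R)-3-{(3R)-4-[(methoxymethoxy)methyl]-3-methylpent-4-en-1-yl}-2-methyloxiran-2-yl]but-3-en-1-ol | COCOCC(=C)[C@H](C)CC[C@H]1O[C@]1(C)[C@H](O)[C@@H](OCOC)C=C | intermediate
11 | (3S,4R,5S,9R)-3-(methoxymethoxy)-10-[(methoxymethoxy)methyl]-5,9-dimethylundeca-1,10-diene-4,5-diol | COCOCC(=C)[C@H](C)CCC[C@](C)(O)[C@H](O)[C@@H](OCOC)C=C | intermediate
12 | 2-methylpropanoyl chloride | CC(C)C(Cl)=O | starting material
13 | (3S,4R,5S,9R)-5-hydroxy-3-(methoxymethoxy)-10-[(methoxymethoxy)methyl]-5,9-dimethylundeca-1,10-dien-4-yl 2-methylpropanoate | COCOCC(=C)[C@H](C)CCC[C@](C)(O)[C@H](OC(=O)C(C)C)[C@@H](OCOC)C=C | intermediate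
14 | (3S,4R,5S,9R)-3,5-dihydroxy-10-(hydroxymethyl)-5,9-dimethylundeca-1,10-dien-4-yl 2-methylpropanoate | OCC(=C)[C@H](C)CCC[C@](C)(O)[C@H](OC(=O)C(C)C)[C@@H](O)C=C | intermediate
15 | (3S,4R,5S,9R)-10-formyl-3,5-dihydroxy-5,9-dimethylundeca-1,10-dien-4-yl 2-methylpropanoate | O=CC(=C)[C@H](C)CCC[C@](C)(O)[C@H](OC(=O)C(C)C)[C@@H](O)C=C | intermediate
16 | 2-(bromomethyl)prop-2-enoic acid | C=C(CBr)C(=O)O | starting material
17 | (3S,4R,5S,9R)-10-formyl-5-hydroxy-5,9-dimethyl-4-[(2-methylpropanoyl)oxy]undeca-1,10-dien-3-yl 2-(bromomethyl)prop-2-enoate | O=CC(=C)[C@H](C)CCC[C@](C)(O)[C@H](OC(=O)C(C)C)[C@@H](OC(=O)C(=C)CBr)C=C | intermediate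
18 | (1R,2S,6R)-1-[(2S)-4-(bromomethyl)-5-oxo-2,5-dihydrofuran-2-yl]-7-formyl-2-hydroxy-2,6-dimethyloct-7-en-1-yl 2-methylpropanoate | O=CC(=C)[C@H](C)CCC[C@](C)(O)[C@H](OC(=O)C(C)C)[C@H]1OC(=O)C(CBr)=C1 | intermediate
19 | (2R)-2-methylbutanoic acid | CC[C@@H](C)C(=O)O | starting material
20 | (2R)-2-methylbutanoic anhydride | CC[C@@H](C)C(=O)OC(=O)[C@H](C)CC | intermediate
21 | (3aR,4R,6R,10S,11R,11aS)-10-hydroxy-6,10-dimethyl-3,5-dimethylidene-11-[(2-methylpropanoyl)oxy]-2-oxododecahydrocyclodeca[b]furan-4-yl (2R)-2-methylbutanoate | C=C1C(=O)O[C@H]2[C@H]1[C@@H](OC(=O)[C@H](C)CC)C(=C)[C@H](C)CCC[C@](C)(O)[C@@H]2OC(=O)C(C)C | intermediate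
22 | (3aS,4R,6R,10S,11R,11aS)-10-hydroxy-6,10-dimethyl-3-methylidene-11-[(2-methylpropanoyl)oxy]-2,5-dioxododecahydrocyclodeca[b]furan-4-yl (2R)-2-methylbutanoate (CNP0071420.1) | C=C1C(=O)O[C@H]2[C@H]1[C@@H](OC(=O)[C@H](C)CC)C(=O)[C@H](C)CCC[C@](C)(O)[C@@H]2OC(=O)C(C)C | target

## Step count and risk assessment

Total step count: 16 (15 on the main line plus the preparation of anhydride 20).
Longest linear sequence: 15 steps (1 to 22 through steps 1–13, 15 and 16).

The three steps most likely to fail: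

**Step 15 (the proposed new macrocyclisation).** Risks are oligomerisation, sluggish acyl-transfer turnover of chromium, and attack on the wrong aldehyde face in the medium-ring transition state. The fallback uses known chemistry, sets out from 18 and comes back to the route at 21. The ring is closed by the classical stoichiometric Barbier protocol established for 3-(bromomethyl)furanones (Zn dust, THF/sat. aq. NH4Cl, high dilution by slow addition, water-tolerant and compatible with enals), giving the free C8 alcohol (3aR,4R,6R,10S,11R,11aS)-4,10-dihydroxy-6,10-dimethyl-3,5-dimethylidene-2-oxododecahydrocyclodeca[b]furan-11-yl 2-methylpropanoate F4. Bond formation is thus decoupled from esterification, and the ester is introduced afterwards by a separate acylation with anhydride 20 (DMAP, Et3N, CH2Cl2, 0 °C), which gives 21.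

**Step 16 (chemoselective ozonolysis).** The C9 methylidene is deactivated by the allylic ester, so the rate margin over the α-methylene lactone may be small. The fallback sets out from 21 and comes back at 22 by replacing ozone with a peracid, to which the electron-poor α-methylene lactone is inert. mCPBA (NaHCO3, CH2Cl2, 0 °C to rt) epoxidises only the C9 methylidene to give (3aS,4R,6R,10S,11R,11aS)-10-hydroxy-6,10-dimethyl-3-methylidene-11-[(2-methylpropanoyl)oxy]-2-oxodecahydro-2H-spiro[cyclodeca[b]furan-5,2'-oxiran]-4-yl (2R)-2-methylbutanoate F5 (both epimers at the spiro carbon). Periodic acid (H5IO6, THF/H2O, 0 °C) then hydrolyses and cleaves the terminal epoxide to the ketone 22.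

**Step 13 (ring-closing metathesis of an α-(bromomethyl)acrylate).** The trisubstituted, electron-poor, bromine-bearing olefin may close slowly or the allylic bromide may degrade the catalyst. The fallback sets out from 15 and comes back at 18, introducing bromine only after the ring is closed. Acylation of 15 with acryloyl chloride (i-Pr2NEt, CH2Cl2, −78 to 0 °C) gives (3S,4R,5S,9R)-10-formyl-5-hydroxy-5,9-dimethyl-4-[(2-methylpropanoyl)oxy]undeca-1,10-dien-3-yl prop-2-enoate F1. Morita–Baylis–Hillman hydroxymethylation of the acrylate (paraformaldehyde, DABCO, dioxane/H2O, rt) gives (3S,4R,5S,9R)-10-formyl-5-hydroxy-5,9-dimethyl-4-[(2-methylpropanoyl)oxy]undeca-1,10-dien-3-yl 2-(hydroxymethyl)prop-2-enoate F2. Ring-closing metathesis of this bromine-free acrylate (second-generation Grubbs catalyst, CH2Cl2, 40 °C) gives (1R,2S,6R)-7-formyl-2-hydroxy-1-[(2S)-4-(hydroxymethyl)-5-oxo-2,5-dihydrofuran-2-yl]-2,6-dimethyloct-7-en-1-yl 2-methylpropanoate F3. Appel bromination (CBr4, PPh3, CH2Cl2, 0 °C) then returns to 18.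

## Further compounds

F1 | step 13 | (3S,4R,5S,9R)-10-formyl-5-hydroxy-5,9-dimethyl-4-[(2-methylpropanoyl)oxy]undeca-1,10-dien-3-yl prop-2-enoate | O=CC(=C)[C@H](C)CCC[C@](C)(O)[C@H](OC(=O)C(C)C)[C@@H](OC(=O)C=C)C=C
F2 | step 13 | (3S,4R,5S,9R)-10-formyl-5-hydroxy-5,9-dimethyl-4-[(2-methylpropanoyl)oxy]undeca-1,10-dien-3-yl 2-(hydroxymethyl)prop-2-enoate | O=CC(=C)[C@H](C)CCC[C@](C)(O)[C@H](OC(=O)C(C)C)[C@@H](OC(=O)C(=C)CO)C=C
F3 | step 13 | (1R,2S,6R)-7-formyl-2-hydroxy-1-[(2S)-4-(hydroxymethyl)-5-oxo-2,5-dihydrofuran-2-yl]-2,6-dimethyloct-7-en-1-yl 2-methylpropanoate | O=CC(=C)[C@H](C)CCC[C@](C)(O)[C@H](OC(=O)C(C)C)[C@H]1OC(=O)C(CO)=C1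
F4 | step 15 | (3aR,4R,6R,10S,11R,11aS)-4,10-dihydroxy-6,10-dimethyl-3,5-dimethylidene-2-oxododecahydrocyclodeca[b]furan-11-yl 2-methylpropanoate | C=C1C(=O)O[C@H]2[C@H]1[C@@H](O)C(=C)[C@H](C)CCC[C@](C)(O)[C@@H]2OC(=O)C(C)C
F5 | step 16 | (3aS,4R,6R,10S,11R,11aS)-10-hydroxy-6,10-dimethyl-3-methylidene-11-[(2-methylpropanoyl)oxy]-2-oxodecahydro-2H-spiro[cyclodeca[b]furan-5,2'-oxiran]-4-yl (2R)-2-methylbutanoate | C=C1C(=O)O[C@H]2[C@H]1[C@@H](OC(=O)[C@H](C)CC)C3(CO3)[C@H](C)CCC[C@](C)(O)[C@@H]2OC(=O)C(C)C
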